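Target takes one coupling partner per molecule, and second product takes another. Both steps draw on the same charge, so the next run hangs on how much partner target can expect.

| setting | Friday's | flask |
|---|---|---|
| solid substrate | 2 mM | 2.0 mM |
| second substrate | 1 mM | 1.00 mM |
| coupling partner | 3.6 mM | 1.80 mM |
| free catalyst | 0.30 mM | 0.30 mM |
| remark | run made earlier |  |
| time |  | 2.5 min |

Friday's run (percent of the solid substrate charged)

| time / s | target / % | starting material / % |
|---|---|---|
| 10.0 | 6 | 4 |
| 15.0 | 6 | 11 |
| 25.0 | 8 | 12 |
| 30.0 | 16 | 12 |
| 40.0 | 22 | 6 |
| 50.0 | 27 | 13 |

(standard deviation of a reading: 2 percentage points)

- solid substrate is a solid; its amount is given per volume of the solution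
- the numbers in the tables scatter by 2 percentage points (one standard deviation)
- steps thought possible: second substrate + free catalyst <-> catalyst intermediate B; starting material <-> dormant form; solid substrate <-> starting material; coupling partner + catalyst intermediate A -> free catalyst + target; starting material + free catalyst <-> catalyst intermediate A; coupling partner + catalyst intermediate B -> free catalyst + second product
- at the start none of the solid substrate is in solution
- starting material means what is dissolved; the solid is not counted in it

1. the target standing at 2.5 min, as a percentage of the solid substrate charged
2. concentration of starting material in solution at 2.5 min, in percent of saturation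

What the partner leaves for target, once second substrate has taken one partner each, counted per solid substrate charged, is the partner budget W, here 40.0 %. On Friday's charges the same reckoning gives 130 %, more than the solid substrate charged. In the new flask W is less than that charge, which makes coupling partner the limiting reagent for target.

Friday's target reads 27 % at 50.0 s. My own reckoning takes the rate as proportional to partner, so this flask starts at half that pace. At that pace, W fills in 2.47 min, about the planned 2.5 min. The pace falls as partner is used, so I expect target somewhat under W at the stop. The decision is to charge the recipe as it stands and stop at 2.5 min.

The forecast gives 32 % of target and 88 % of saturation at the stop, holding of Friday's run that “the solution sits fairly near saturation”.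

The flask gives 33.6 % of target and 17.4 % of saturation.

    second substrate + free catalyst ⇌ catalyst intermediate B (K = 440 M⁻¹, k = 300 M⁻¹ s⁻¹)
    starting material ⇌ dormant form (K = 7.20, k = 0.790 s⁻¹)
    solid substrate ⇌ starting material, rate k3*(cs3 - [starting material]) while solid is left; crystals form when [starting material] > cs3 (solubility = 0.900 mM, k = 0.0700 s⁻¹)
    coupling partner + catalyst intermediate A → free catalyst + target (k = 310 M⁻¹ s⁻¹)
    starting material + free catalyst ⇌ catalyst intermediate A (K = 800 M⁻¹, k = 570 M⁻¹ s⁻¹)
    coupling partner + catalyst intermediate B → free catalyst + second product (k = 560 M⁻¹ s⁻¹)

In this flask, the turning of second substrate and free catalyst into catalyst intermediate B has half its turnover up to the stop behind it by 0.256 min, earlier than the stop at 2.5 min. Second product stands at 0.960 mM at 2.50 min, and target stands 6.4 percentage points under W with 9.3 % of the partner left. In this flask, solid substrate stands at 0 % by 1.25 min, and at 2.50 min starting material stands at 7.83 % of the solid charged, against 57.1 % as dormant form. In the neighbour flask charged with 0.40 mM of second substrate, W is 70.0 %, and target stands at 47.8 % with 25 % of its partner left.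

The numbers in the tables were generated by integration for an exercise; the scatter is artificial.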